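G comes from L through X, but L also goes to J, X turns into D, and G turns into Q.

    L + X → X + G (k1 = 57.2 M⁻¹ min⁻¹)
    L → J (k2 = 0.0418 min⁻¹)
    X → D (k3 = 0.0346 min⁻¹)
    G → Q (k4 = 0.00881 min⁻¹)

all flasks: X 1.3 mM
- gamma: L 0.26 M (fed, over 64.0 min); time 80 min; a stirred flask in which L is dosed at a steady rate over 64.0 min without added volume, worked up at 80 min
- epsilon: L 0.26 M; a single well-mixed tank run continuously and read at steady state, 80 min in it on average
- alpha: L 0.26 M; time 80 min; a closed flask charged with all of it at once and left for 80 min

- the set-up with the highest share of G in all that became G or J or Q, at the outlet or at the end ("none" if the first two lie within 2 percentage points) (gamma / epsilon / alpha / none)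
- share of G in all that became G or J or Q, at the outlet or at the end, gamma
- share of G in all that became G or J or Q, at the outlet or at the end, epsilon
- share of G in all that became G or J or Q, at the outlet or at the end, alpha

- the stated concentrations are those of everything mixed, before any reaction; amounts are the same in each set-up
- the feed brings no volume worth counting
- run time (gamma): 80 min

At a given X, L is first order on both routes, the catalysed step being pseudo-first-order in L. So I reckoned with the crossing level of X, the level at which both routes take L equally fast, which is the rate constant of the loss to J over that of the catalysed step: 0.731 mM. At a level x, the fraction x/(x + crossing level) of the L reacting goes to the G side. The charge of 1.3 mM stands above the crossing level, and X falls through it at 16.6 min.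

Charging at once (alpha) left 19.5% of L by that time, by my hand, with the fraction sliding from 64.0% to 50.0%. Taking the midpoint, 57.0%, and ageing G from the middle of that stretch, I got 30.3%. Dosing (gamma) brought a quarter of L in before the crossing. The fraction averaged evenly over the dose was 38.1%, and with G aged from the crossing time, and the lag of L uncounted, I got 21.8%. Back-mixing (epsilon) held X at 0.345 mM, below the crossing level. That gave a fraction of 32.1%, and with 58.7% of it surviving as G, 18.8%. I chose alpha.

The forecast named alpha, with 21% for gamma, 18.8% for epsilon and 29.5% for alpha, on the ground that “the all-at-once batch puts the most L in front of undecayed catalyst”.

The flask gave alpha, with 21.1% in gamma, 18.8% in epsilon and 29.6% in alpha. The main reason the share in alpha stood as high as 29.6% was the length of the run: at 800 min it was 0.0519%.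

Part of the low share in epsilon is due to the turning of X into D, which held X under the crossing level. With that step struck out, X stays at 1.3 mM, above the level, so the same rule gave 64.0% on the G side and, with 58.7% surviving, 37.6% in epsilon. The run gave 37.5%, which put epsilon 3.3 percentage points ahead of alpha.

The constants were chosen freely; what happens was integrated by code.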